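Ring B (the furanone ring) holds a fully substituted hemiketal carbon C2 that carries O1 and the methylene C1', and C1' is bonded to the sp2 carbon C2' of the farnesyl chain. Both bonds, O1–C2 and C1'–C2', are therefore cut together, which leads back to a C2=C1' double bond. In the forward sense a chiral palladium catalyst adds the phenol oxygen and an (E)-alkenyl group across that double bond, closing ring B and setting C2 in one operation. The precursor is a 2-hydroxyaryl 1-(methoxymethoxy)vinyl ketone; its partner is a C14 (E)-alkenyl pinacol boronate. Mild removal of two methoxymethyl groups then frees the hemiketal.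

Key step: step 10

Assumption (remark on the chemistry): the neutral C2 hemiketal of the target is taken to be configurationally stable at or below room temperature without acid or base, although it could in principle open to the 1,2-diketone; the last step and its work-up are chosen for that reason.

Remark on descriptors: the same spatial arrangement at C2 is named 2S in the ketals 20 and 21 and 2R in the target 22, because exchanging OH for O–CH2 or O–Si reverses the CIP ranking of the two oxygen substituents.

**Route**

Step 1
Reactants: 1 1-(2,4-dihydroxyphenyl)propan-1-one (2,4-dihydroxypropiophenone)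
Product: 2 1-[2-hydroxy-4-(methoxymethoxy)phenyl]propan-1-one
Conditions: MOMCl (1.05 equiv), K2CO3, acetone, 0 °C to rt
Reagents that add atoms: chloromethyl methyl ether (MOMCl), COCCl
Why: Williamson-type O-alkylation with a chloromethyl ether, in which the 4-hydroxyl is the more acidic and accessible phenol while the 2-hydroxyl is held in a hydrogen bond to the ketone, so one equivalent of MOMCl with a weak base should etherify O4 selectively.

Step 2
Reactants: 2 1-[2-hydroxy-4-(methoxymethoxy)phenyl]propan-1-one
Product: 4 1-[4-(methoxymethoxy)-2-(triisopropylsilyloxy)phenyl]propan-1-one, via sodium phenoxide 3 (not isolated)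
Conditions: NaH, THF–DMF (4:1), 0 °C; then TIPSCl, 0 °C to rt
Reagents that add atoms: chlorotriisopropylsilane (TIPSCl), CC(C)[Si](Cl)(C(C)C)C(C)C
Why: Silylation of a preformed phenoxide, in which irreversible deprotonation breaks the hydrogen bond and the phenoxide 3 attacks the silyl chloride at oxygen, giving an aryl silyl ether that is orthogonal to both methoxymethyl groups and stable to the base of step 4.

Step 3
Reactants: 4 1-[4-(methoxymethoxy)-2-(triisopropylsilyloxy)phenyl]propan-1-one
Product: 5 1-[4-(methoxymethoxy)-2-(triisopropylsilyloxy)phenyl]propane-1,2-dione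
Conditions: SeO2 (1.1 equiv), pyridine (2 equiv), 1,4-dioxane/H2O (30:1), 90 °C
Reagents that add atoms: selenium dioxide, O=[Se]=O
Why: Riley oxidation, in which selenous acid attacks the enol of the aryl ketone and turns the only enolisable methylene into a carbonyl group, while the near-stoichiometric charge limits further oxidation of the new acetyl methyl and pyridine buffers the medium so that the acetal and silyl ethers should survive.

Step 4
Reactants: 5 1-[4-(methoxymethoxy)-2-(triisopropylsilyloxy)phenyl]propane-1,2-dione
Product: 7 2-(methoxymethoxy)-1-[4-(methoxymethoxy)-2-(triisopropylsilyloxy)phenyl]prop-2-en-1-one, via potassium enolate 6 (not isolated)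
Conditions: KN(SiMe3)2, THF–DMPU, −78 °C (diketone added to the base); then MOMCl, −78 to −40 °C
Reagents that add atoms: chloromethyl methyl ether (MOMCl), COCCl
Why: O-Alkylation of a ketone enolate with a chloromethyl ether, in which the diketone can enolise only toward its methyl group and the potassium enolate 6 in a dipolar medium should react with the hard, oxocarbenium-like electrophile at oxygen to give the 2-alkoxy enone.

Step 5
Reactants: 7 2-(methoxymethoxy)-1-[4-(methoxymethoxy)-2-(triisopropylsilyloxy)phenyl]prop-2-en-1-one
Product: 8 1-[2-hydroxy-4-(methoxymethoxy)phenyl]-2-(methoxymethoxy)prop-2-en-1-one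
Conditions: Bu4NF (1.1 equiv), AcOH (1.2 equiv), THF, −20 to 0 °C
Reagents that add atoms: none
Why: Fluoride-mediated desilylation, in which an aryl silyl ether ortho to a carbonyl group is cleaved fast and the acetic acid buffer protonates the phenoxide at once, so that neither oxa-Michael closure nor loss of the acetals should occur and the free phenol appears only directly before the key step.

Step 6
Reactants: 9 trimethyl(prop-1-yn-1-yl)silane [1-(trimethylsilyl)propyne]; 10 geranyl bromide, (2E)-1-bromo-3,7-dimethylocta-2,6-diene
Product: 12 [(5E)-6,10-dimethylundeca-5,9-dien-1-yn-1-yl]trimethylsilane, via propargyllithium 11 (not isolated)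
Conditions: n-BuLi, THF, −78 to −20 °C; then 10, −78 °C to rt
Reagents that add atoms: none
Why: Propargylic lithiation followed by SN2 alkylation, in which n-BuLi removes a methyl proton of the silyl-capped propyne and the propargyllithium 11 displaces the primary allylic bromide at its α-carbon, leaving the E double bond of the geranyl unit untouched.

Step 7
Reactants: 12 [(5E)-6,10-dimethylundeca-5,9-dien-1-yn-1-yl]trimethylsilane
Product: 13 (5E)-6,10-dimethylundeca-5,9-dien-1-yne
Conditions: K2CO3 (0.2 equiv), MeOH, rt
Reagents that add atoms: none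
Why: Base-catalysed protodesilylation of an alkynylsilane, in which methoxide attacks silicon and methanol protonates the acetylide without touching the isolated alkenes.

Step 8
Reactants: 13 (5E)-6,10-dimethylundeca-5,9-dien-1-yne
Product: 15 (1E,5E)-1-iodo-2,6,10-trimethylundeca-1,5,9-triene, via alkenylalane 14 (not isolated)
Conditions: Me3Al (2 equiv), Cp2ZrCl2 [(C5H5)2ZrCl2, 0.25 equiv], CH2Cl2, 0 °C to rt; then I2, THF, −30 to 0 °C
Reagents that add atoms: trimethylaluminium, C[Al](C)C; iodine, II
Why: Negishi zirconium-catalysed carboalumination followed by iododealumination, in which methyl and aluminium add syn across the terminal alkyne with aluminium on the terminal carbon and iodine replaces aluminium with retention, so the new trisubstituted double bond is E.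

Step 9
Reactants: 15 (1E,5E)-1-iodo-2,6,10-trimethylundeca-1,5,9-triene
Product: 18 4,4,5,5-tetramethyl-2-[(1E,5E)-2,6,10-trimethylundeca-1,5,9-trien-1-yl]-1,3,2-dioxaborolane, via alkenyllithium 16 (not isolated), via lithium borate 17 (not isolated)
Conditions: t-BuLi (2.1 equiv), Et2O, −78 °C; then iPrOBpin, −78 °C to rt; then H2O
Reagents that add atoms: 2-isopropoxy-4,4,5,5-tetramethyl-1,3,2-dioxaborolane (iPrOBpin), CC(C)OB1OC(C)(C)C(C)(C)O1
Why: Lithium–iodine exchange followed by borylation, in which exchange at low temperature retains the alkene geometry, the alkenyllithium 16 adds to boron to give the borate 17, and loss of isopropoxide on aqueous quench leaves the pinacol boronate.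

Step 10
Reactants: 8 1-[2-hydroxy-4-(methoxymethoxy)phenyl]-2-(methoxymethoxy)prop-2-en-1-one; 18 4,4,5,5-tetramethyl-2-[(1E,5E)-2,6,10-trimethylundeca-1,5,9-trien-1-yl]-1,3,2-dioxaborolane
Product: 20 (2S)-2,6-bis(methoxymethoxy)-2-[(2E,6E)-3,7,11-trimethyldodeca-2,6,10-trien-1-yl]-1-benzofuran-3(2H)-one, via alkylpalladium trifluoroacetate 19 (not isolated)
Conditions: Pd(OCOCF3)2 (10 mol %), (S,S)-Bn-BOXAX [(S)-2,2'-bis((4S)-4-benzyl-4,5-dihydrooxazol-2-yl)-1,1'-binaphthyl, 40 mol %], p-benzoquinone (2 equiv), 18 (1.5 equiv), H2O (2 equiv), CH2Cl2, 0 °C to rt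
Reagents that add atoms: none
Why: Proposed new method: The ligated Pd(OCOCF3)2 (divalent palladium) binds the C2=C1' enol-ether double bond of 8, the ortho-phenol oxygen adds to C2 (oxypalladation), and the σ-alkylpalladium 19 at C1' cannot undergo β-hydride elimination because C2 is now fully substituted, so it lives long enough to take the (E)-alkenyl group from 18 by transmetalation and to form C1'–C2' by reductive elimination with retention of alkene geometry, after which p-benzoquinone returns zerovalent palladium to divalent palladium. The closest known reaction type is the enantioselective Wacker-type cyclisation of phenols onto 1,1-disubstituted alkenes in which the β-hydrogen-free alkylpalladium is intercepted by a second component (domino Wacker–Heck and Wacker–carbonylation), combined with the boron-to-palladium transfer known from oxidative boron-Heck couplings; interception by an alkenylboronate and the use of a 2-alkoxy enone as the alkene are untested. Ring B closes in the 5-exo-trig mode by attack of O1 on C2. The stereocentre C2 is set in the oxypalladation, where the chiral bis(oxazoline) ligand on palladium selects one face of the alkene; the sense of induction has to be established by experiment and the enantiomeric ligand is used if it proves opposite to 2S. The step needs attack at C2 instead of 6-endo conjugate addition at C1' and needs oxypalladation to precede transmetalation: the methoxymethoxy donor on C2 makes C2 the electrophilic end of the palladium-bound alkene, the pinacol boronate transmetalates slowly, and the excess ligand buffers the CF3CO2H that could otherwise protonate the enol ether. β-Oxygen elimination from 19 is expected to expel the better leaving group, the aryloxide, which only reverses the ring closure.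

Step 11
Reactants: 20 (2S)-2,6-bis(methoxymethoxy)-2-[(2E,6E)-3,7,11-trimethyldodeca-2,6,10-trien-1-yl]-1-benzofuran-3(2H)-one
Product: 22 (2R)-2,6-dihydroxy-2-[(2E,6E)-3,7,11-trimethyldodeca-2,6,10-trien-1-yl]-1-benzofuran-3(2H)-one, via bis(trimethylsilyl) ether 21 (not isolated)
Conditions: Me3SiOTf (4 equiv), 2,2'-bipyridyl (6 equiv), CH2Cl2, 0 °C; then H2O, 0 °C; work-up with pH 7 phosphate buffer
Reagents that add atoms: none
Why: Silyl triflate–bipyridyl cleavage of methoxymethyl ethers, in which the silylated bipyridinium exchanges each O–CH2OMe for O–SiMe3 under non-acidic conditions (the ketal oxygen is as poor a donor as an aryl oxygen, so the methoxymethyl cation should leave toward bipyridyl and not stay on the substrate next to the C2'=C3' double bond) and water then hydrolyses both silyl ethers, so no bond to C2 is broken and the configuration set in step 10 should be retained.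

**Compound list**

1 | 1-(2,4-dihydroxyphenyl)propan-1-one | CCC(=O)c1ccc(O)cc1O | starting material
2 | 1-[2-hydroxy-4-(methoxymethoxy)phenyl]propan-1-one | CCC(=O)c1ccc(OCOC)cc1O | intermediate
3 | sodium 5-(methoxymethoxy)-2-propanoylphenolate | CCC(=O)c1ccc(OCOC)cc1[O-].[Na+] | intermediate
4 | 1-[4-(methoxymethoxy)-2-(triisopropylsilyloxy)phenyl]propan-1-one | CCC(=O)c1ccc(OCOC)cc1O[Si](C(C)C)(C(C)C)C(C)C | intermediate
5 | 1-[4-(methoxymethoxy)-2-(triisopropylsilyloxy)phenyl]propane-1,2-dione | CC(=O)C(=O)c1ccc(OCOC)cc1O[Si](C(C)C)(C(C)C)C(C)C | intermediate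
6 | potassium 3-[4-(methoxymethoxy)-2-(triisopropylsilyloxy)phenyl]-3-oxoprop-1-en-2-olate | C=C([O-])C(=O)c1ccc(OCOC)cc1O[Si](C(C)C)(C(C)C)C(C)C.[K+] | intermediate
7 | 2-(methoxymethoxy)-1-[4-(methoxymethoxy)-2-(triisopropylsilyloxy)phenyl]prop-2-en-1-one | C=C(OCOC)C(=O)c1ccc(OCOC)cc1O[Si](C(C)C)(C(C)C)C(C)C | intermediate
8 | 1-[2-hydroxy-4-(methoxymethoxy)phenyl]-2-(methoxymethoxy)prop-2-en-1-one | C=C(OCOC)C(=O)c1ccc(OCOC)cc1O | intermediate
9 | trimethyl(prop-1-yn-1-yl)silane | CC#C[Si](C)(C)C | starting material
10 | geranyl bromide, (2E)-1-bromo-3,7-dimethylocta-2,6-diene | CC(C)=CCC/C(C)=C/CBr | starting material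
11 | [3-(trimethylsilyl)prop-2-yn-1-yl]lithium | [Li]CC#C[Si](C)(C)C | intermediate
12 | [(5E)-6,10-dimethylundeca-5,9-dien-1-yn-1-yl]trimethylsilane | CC(C)=CCC/C(C)=C/CCC#C[Si](C)(C)C | intermediate
13 | (5E)-6,10-dimethylundeca-5,9-dien-1-yne | CC(C)=CCC/C(C)=C/CCC#C | intermediate
14 | dimethyl[(1E,5E)-2,6,10-trimethylundeca-1,5,9-trien-1-yl]alumane | CC(C)=CCC/C(C)=C/CC/C(C)=C/[Al](C)C | intermediate
15 | (1E,5E)-1-iodo-2,6,10-trimethylundeca-1,5,9-triene | CC(C)=CCC/C(C)=C/CC/C(C)=C/I | intermediate
16 | [(1E,5E)-2,6,10-trimethylundeca-1,5,9-trien-1-yl]lithium | CC(C)=CCC/C(C)=C/CC/C(C)=C/[Li] | intermediate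
17 | lithium isopropoxy(pinacolato)[(1E,5E)-2,6,10-trimethylundeca-1,5,9-trien-1-yl]borate | [Li+].CC(C)=CCC/C(C)=C/CC/C(C)=C/[B-]1(OC(C)C)OC(C)(C)C(C)(C)O1 | intermediate
18 | 4,4,5,5-tetramethyl-2-[(1E,5E)-2,6,10-trimethylundeca-1,5,9-trien-1-yl]-1,3,2-dioxaborolane | CC(C)=CCC/C(C)=C/CC/C(C)=C/B1OC(C)(C)C(C)(C)O1 | intermediate
19 | {[2,6-bis(methoxymethoxy)-3-oxo-2,3-dihydro-1-benzofuran-2-yl]methyl}palladium trifluoroacetate (C2 arranged as in 20; chiral ligand not drawn) | FC(F)(F)C(=O)O[Pd]C[C@@]1(OCOC)Oc2cc(OCOC)ccc2C1=O | intermediate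
20 | (2S)-2,6-bis(methoxymethoxy)-2-[(2E,6E)-3,7,11-trimethyldodeca-2,6,10-trien-1-yl]-1-benzofuran-3(2H)-one | CC(C)=CCC/C(C)=C/CC/C(C)=C/C[C@@]1(OCOC)Oc2cc(OCOC)ccc2C1=O | intermediate
21 | (2S)-2-[(2E,6E)-3,7,11-trimethyldodeca-2,6,10-trien-1-yl]-2,6-bis(trimethylsilyloxy)-1-benzofuran-3(2H)-one | CC(C)=CCC/C(C)=C/CC/C(C)=C/C[C@@]1(O[Si](C)(C)C)Oc2cc(O[Si](C)(C)C)ccc2C1=O | intermediate
22 | (2R)-2,6-dihydroxy-2-[(2E,6E)-3,7,11-trimethyldodeca-2,6,10-trien-1-yl]-1-benzofuran-3(2H)-one | CC(C)=CCC/C(C)=C/CC/C(C)=C/C[C@@]1(O)Oc2cc(O)ccc2C1=O | target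

**Step count and risks**

Total steps: 11. Longest linear sequence: 7 steps (steps 1 to 5, then 10 and 11, from compound 1); the boronate branch is 4 steps (6 to 9) before the coupling.

Steps most likely to fail:

1. Step 10 (Proposed new method).
   - What may go wrong: the phenol may add to C1' (6-endo conjugate addition), or add under acid catalysis without palladium. The boronate may transmetalate before oxypalladation, which leads to conjugate alkenylation of the enone, homocoupling or addition to the quinone. The alkylpalladium may lose the methoxymethoxy group by β-oxygen elimination, and facial selectivity may be poor.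
   - Fallback (known chemistry): it sets out from the silyl-protected enone 7 and boronate 18 and comes back at ketal 20. Rhodium-catalysed conjugate addition of 18 to 7 ([Rh(OH)(cod)]2, cod = 1,5-cyclooctadiene, dioxane/H2O, 40 °C; Hayashi–Miyaura type) should form the C1'–C2' bond and give the racemic ketone F1. Buffered fluoride as in step 5 frees the phenol F2. Double deprotonation with LiN(SiMe3)2 (THF, −78 °C) gives the dilithium phenoxide-enolate F3, and iodine converts it into the α-iodo ketone F4. F4 closes ring B by intramolecular displacement of iodide by the phenoxide (the classical closure of benzofuran-3(2H)-ones) to the racemic ketal F5. Preparative HPLC on a chiral stationary phase then delivers the configurationally stable (2S)-ketal 20.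

2. Step 11.
   - What may go wrong: electrophilic activation of the ketal methoxymethyl group may cause ionisation at C2 or capture of the O–CH2 cation by the C2'=C3' double bond (Prins-type closure). The freed hemiketal may also lose configuration by ring opening in the presence of the pyridinium salt.
   - Fallback: it changes the protecting group on the C2 oxygen to one removed by oxidation. It sets out from diketone 5 (through its enolate 6) and comes back at the bis(silyl) ether 21 and so at 22. Enolate 6 is alkylated with 4-methoxybenzyl chloromethyl ether in place of MOMCl to give the enol ether F6. Desilylation as in step 5 gives the phenol F7. Oxy-alkenylation with 18 under the conditions of step 10 gives, through the alkylpalladium species F8, the ketal F9. DDQ in CH2Cl2/pH 7 buffer removes the (4-methoxybenzyloxy)methyl group by benzylic oxidation, far from C2 and from the chain, and leaves the hemiketal F10. Me3SiOTf/2,2'-bipyridyl then exchanges only the aryl methoxymethyl ether, the class of ether for which this exchange is established, and silylates the hemiketal hydroxyl, giving 21, which water hydrolyses to 22.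

3. Step 4.
   - What may go wrong: the enolate may condense with unreacted diketone during deprotonation, or the electrophile may attack carbon instead of oxygen.
   - Fallback: it sets out from diketone 5 and comes back at the potassium enolate 6. Soft enolisation (Me3SiCl, NaI, Et3N, MeCN, 0 °C) gives the isolable 2-silyloxy enone F11 with no free enolate in the presence of the diketone. KOt-Bu in THF–DMPU at −78 °C then cleaves the Si–O bond and releases enolate 6 free of amine and of diketone, and it is alkylated at once with MOMCl as in step 4 to give 7.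

Further compounds

F1 | step 10 | (4E,8E)-2-(methoxymethoxy)-1-[4-(methoxymethoxy)-2-(triisopropylsilyloxy)phenyl]-5,9,13-trimethyltetradeca-4,8,12-trien-1-one (racemic) | CC(C)=CCC/C(C)=C/CC/C(C)=C/CC(OCOC)C(=O)c1ccc(OCOC)cc1O[Si](C(C)C)(C(C)C)C(C)C
F2 | step 10 | (4E,8E)-1-[2-hydroxy-4-(methoxymethoxy)phenyl]-2-(methoxymethoxy)-5,9,13-trimethyltetradeca-4,8,12-trien-1-one (racemic) | CC(C)=CCC/C(C)=C/CC/C(C)=C/CC(OCOC)C(=O)c1ccc(OCOC)cc1O
F3 | step 10 | dilithium phenoxide-enolate of F2 | [Li+].[Li+].CC(C)=CCC/C(C)=C/CC/C(C)=C/CC(OCOC)=C([O-])c1ccc(OCOC)cc1[O-]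
F4 | step 10 | lithium phenoxide of the 2-iodo ketone derived from F2 | [Li+].CC(C)=CCC/C(C)=C/CC/C(C)=C/CC(I)(OCOC)C(=O)c1ccc(OCOC)cc1[O-]
F5 | step 10 | racemic 2,6-bis(methoxymethoxy)-2-[(2E,6E)-3,7,11-trimethyldodeca-2,6,10-trien-1-yl]-1-benzofuran-3(2H)-one | CC(C)=CCC/C(C)=C/CC/C(C)=C/CC1(OCOC)Oc2cc(OCOC)ccc2C1=O
F6 | step 11 | 2-{[(4-methoxybenzyl)oxy]methoxy}-1-[4-(methoxymethoxy)-2-(triisopropylsilyloxy)phenyl]prop-2-en-1-one | C=C(OCOCc1ccc(OC)cc1)C(=O)c1ccc(OCOC)cc1O[Si](C(C)C)(C(C)C)C(C)C
F7 | step 11 | 1-[2-hydroxy-4-(methoxymethoxy)phenyl]-2-{[(4-methoxybenzyl)oxy]methoxy}prop-2-en-1-one | C=C(OCOCc1ccc(OC)cc1)C(=O)c1ccc(OCOC)cc1O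
F8 | step 11 | alkylpalladium trifluoroacetate analogous to 19 with the (4-methoxybenzyloxy)methoxy group on C2 (chiral ligand not drawn) | FC(F)(F)C(=O)O[Pd]C[C@@]1(OCOCc3ccc(OC)cc3)Oc2cc(OCOC)ccc2C1=O
F9 | step 11 | (2S)-2-{[(4-methoxybenzyl)oxy]methoxy}-6-(methoxymethoxy)-2-[(2E,6E)-3,7,11-trimethyldodeca-2,6,10-trien-1-yl]-1-benzofuran-3(2H)-one | CC(C)=CCC/C(C)=C/CC/C(C)=C/C[C@@]1(OCOCc3ccc(OC)cc3)Oc2cc(OCOC)ccc2C1=O
F10 | step 11 | (2R)-2-hydroxy-6-(methoxymethoxy)-2-[(2E,6E)-3,7,11-trimethyldodeca-2,6,10-trien-1-yl]-1-benzofuran-3(2H)-one | CC(C)=CCC/C(C)=C/CC/C(C)=C/C[C@@]1(O)Oc2cc(OCOC)ccc2C1=O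
F11 | step 4 | 1-[4-(methoxymethoxy)-2-(triisopropylsilyloxy)phenyl]-2-(trimethylsilyloxy)prop-2-en-1-one | C=C(O[Si](C)(C)C)C(=O)c1ccc(OCOC)cc1O[Si](C(C)C)(C(C)C)C(C)C
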